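## Structural features

Abruquinone B (13) is an isoflavan quinone: benzene ring A is fused to the dihydropyran ring C (O1, C2, C3, C4, C4a, C8a), and C3 carries ring B, a 1,4-benzoquinone joined through C1' with carbonyl groups at C2' and C5' and methoxy groups at C3' and C4'. Ring A has methoxy groups at C6, C7 and C8, so that together with O1 it is a 1,2,3,4-tetraoxygenated benzene with one hydrogen left at C5. The only stereocentre is C3 (S); it lies between the methylene groups C2 and C4, has no stereogenic neighbour, and its two ring arms differ only in ending at oxygen (C2) or at aryl carbon (C4). The quinone is the fragile part: it is reducible and electrophilic, and C3–H is the γ-hydrogen of the C5'–C6'–C1' enone, so base can tautomerise the quinone towards a quinone methide and erase the stereocentre. Ring A is very electron-rich and limits the choice of oxidant for making the quinone. The real difficulty is twofold: a lone stereocentre at a CH flanked by two CH2 groups and remote from any directing function, and eight oxygen atoms on two rings that must be told apart without long protecting-group sequences. The key step uses the fact that in ring A the carbon C8a bearing O1 stands between C8 (methoxy) and C4a (bound to C4), which is the ipso-heteroatom, ortho-alkyl pattern beside one blocked ortho position that palladium–norbornene catalysis installs on an aryl iodide. The near-symmetry of C3 is used as well, because it lets the stereocentre come from the desymmetrisation of a 3-aryloxetane.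

## Logic of the disconnections

**13 ⇒ 12.** The C2' carbonyl oxygen is removed and C5' returns to a phenol. This keeps the base- and reduction-sensitive quinone, and the acidity it confers on C3–H, out of every earlier step, and turns ring B into an ordinary phenol ether. The forward step must oxidise only the one free phenol, and only at its unsubstituted para carbon C2', without attacking ring A. A nitroxyl radical oxidant that needs a phenolic O–H meets this demand.

**12 ⇒ 11.** The phenolic O–H is exchanged for O–Si. A free phenoxide would compete as a nucleophile in the palladium step and be alkylated by the bromide, so the C5' oxygen is masked and stays distinguishable from the five methyl ethers. The group must survive C–H borylation, an alkoxide base, a silyl bromide and hot carbonate and still leave with fluoride. This points to triisopropylsilyl: a benzyl ether would itself be borylated, an acetal would be cleaved by the silyl bromide, and a smaller silyl group would not survive the bases.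

**11 ⇒ 2 + 10.** Ring C is opened at two bonds at once, C4–C4a and O1–C8a. This is the most simplifying cut: it splits the molecule into a ring A piece with no phenol, no formyl group and no protecting group, and a three-carbon chain that already carries ring B and the stereocentre. C3 is β to both bonds and is not involved. In 10 the leaving group is the bromide that the preceding ring opening delivers directly, and the hydroxyl is left free because it is the nucleophile of the second bond. The forward step must alkylate the ortho carbon before the ipso carbon is functionalised, must stop after one alkylation, and must close the ether by C–O reductive elimination faster than the primary alkoxide loses a β-hydride. It must also be run so that 10 does not close back to 8 or lose HBr.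

**10 ⇒ 8.** The C–Br bond is cut and its carbon is reconnected to the oxygen, giving an achiral four-membered ether. The stereocentre is thereby traced to a choice between two enantiotopic C–O bonds and needs no bond-forming event at C3 itself. The gain is the loss of all stereochemistry from the precursor. The forward step needs a catalyst that delivers bromide to one CH2 group only, and a non-basic release of the hydroxyl so that the ring does not re-form.

**8 ⇒ 6 + 7.** The C1'–C3 bond between ring B and the four-membered ring is cut. Both pieces are then simple, and 7 is commercial. The forward step is an sp2–sp3 coupling at a secondary carbon that must not open the strained ether or remove the silyl group.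

**6 ⇒ 4 ⇒ 3.** The C–B bond at C1' is cut, then the O–Si bond. The position to be functionalised is the only ring hydrogen of 4 without an ortho neighbour, so a sterically governed C–H borylation can find it without a halogen handle. Electrophilic halogenation of 3 would go para to the hydroxyl, the wrong carbon. The demand is regioselectivity, which the substitution pattern supplies.

**2 ⇒ 1.** The C–I bond is cut. In 1 the two positions ortho to a terminal methoxy group are equivalent and are the most activated, so mono-iodination gives the iodide with one methoxy-blocked ortho position and one free ortho hydrogen. That is exactly what the key step requires.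

## Other disconnections considered

**Alternative 1:** The cut takes C2 out of the skeleton as formaldehyde A2 by breaking O1–C2 and C2–C3, and adds a temporary bond from C4 to the C2' oxygen. What remains is the E-stilbene A1, with ring A as a free ortho-vinylphenol and the C2' oxygen of ring B silylated.

- **Forward key step:** a confined chiral imidodiphosphorimidate acid would condense the phenol of A1 with A2. The O-aryl oxocarbenium ion would be attacked by the stilbene carbon C3 (6-endo closure of ring C), and the benzylic cation at C4 would be captured by the C2' oxygen with loss of the silyl group, giving the cis-fused pterocarpan A3. Hydrogenolysis of its benzylic C4–O bond would give the 2'-hydroxyisoflavan A4, whose free para position C5' allows oxidation to 13 in the manner of step 8.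
- **In its favour:** three bonds, two rings and the C3 stereocentre would arise in one catalytic step from a flat, achiral precursor. C2 comes from the cheapest one-carbon unit. Opening pterocarpans to 2'-hydroxyisoflavans by hydrogenolysis is a classical, reliable operation.
- **Against it here:** an oxocarbenium ion made from a phenol and A2 is poorly stabilised. The activated ring positions of A1 (C5 of ring A, C5' and C6' of ring B) invite Friedel–Crafts hydroxymethylation and diarylmethane formation. Under strong acid A1 can also close by itself through addition of the phenol to the protonated alkene. A1 needs ring A as a phenol with an olefination handle, which is the functional-group load the chosen plan avoids.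
- **Comparison:** on structure it is the better of the two, because the stereocentre is created in the ring-forming event and no chiral intermediate exists that could return to an achiral species. The chosen plan sets C3 one step earlier and must carry it through a hot, basic step. On mechanism both key steps are untested as cascades, but each half of the chosen step (ortho alkylation, intramolecular aryl etherification) is individually established, while the first event of the Prins cascade is not. On step economy the two are about equal: the stilbene needs four to five steps and the endgame is also two steps.

**Alternative 2:** Ring A is taken apart completely. C5–C6, C4a–C8a and C8–C8a are cut, leaving the alkenyl(methoxy)carbene complex A5, the enantiopure terminal alkyne A6, and one carbonyl ligand of A5 as the source of C8a and O1.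

- **Forward key step (Dötz benzannulation):** warming A5 with A6 would insert the alkyne and CO and electrocyclise to the arene. After loss of chromium this gives the phenol A7, in which C6, C7 and C8 are methyl ethers and C8a is the only free hydroxyl. Desilylation, Mitsunobu closure of O1–C2, removal of the methoxymethyl group and oxidation of the C2' phenol (para position C5' free) would complete 13.
- **In its favour:** the reaction type is known, and its regiochemistry with terminal alkynes is dependable (the substituted alkyne carbon ends up beside the carbon derived from CO). The four oxygens of ring A are differentiated by construction. Ring C is then closed by a secure Mitsunobu etherification with no risk of β-hydride loss. On precedent and on the security of the ring closure this plan is better than the chosen one.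
- **Against it here:** chromium is used stoichiometrically. A5, with two vinylic methoxy groups, is a donor-stabilised and little-used carbene complex that would have to be built from a lithiated enediol ether, and it may annulate sluggishly or divert to cyclopentannulation. A7 is a para-methoxyphenol in ring A and is therefore easily oxidised to a ring A quinone, in air and with the oxidants normally used to strip chromium. A6 already contains the C3 stereocentre, so the stereochemical problem is not solved but moved into a separate asymmetric synthesis.
- **Comparison:** on structure the two plans are equal in leaving C3 untouched during the key step. On mechanism the alternative is the safer. On step economy it is clearly worse: four steps after the key step instead of two, and a total several steps above the eight of the chosen route.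

**Alternative 3:** The cut is made at C3–C4 and O1–C2 with C2 at the carboxyl level. Ring B stays on the arylacetic acid A8, and ring A becomes the silylated ortho-hydroxybenzyl bromide A9.

- **Forward key step:** fluoride would release the ortho-quinone methide A10 from A9, while a chiral isothiourea turns the in situ mixed anhydride of A8 into a catalyst-bound ammonium enolate. Michael addition of the enolate carbon C3 to the methylene carbon C4 of A10, then lactonisation by the ring A phenoxide (O1–C2), would free the catalyst and give the dihydrocoumarin A11 with the configuration of 13 at C3. The lactone carbonyl would then be removed (reduction to the phenol-alcohol and Mitsunobu closure, or reduction to the lactol and ionic deoxygenation), the benzyl ether hydrogenolysed, and the C5' phenol oxidised as in step 8.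
- **In its favour:** C3 is set and ring C closed in one catalytic enantioselective step from two achiral fragments. The reaction type (ammonium enolates adding to ortho-quinone methides) is known. The benzyl ether is more robust than a silyl ether. In joining stereocontrol to ring formation and in precedent this plan is better than the chosen one.
- **Against it here:** in A11 the new stereocentre is α to an aryl ester carbonyl and benzylic, so it is prone to enolisation under the basic conditions in which it forms and during reduction. C2 arrives at the wrong oxidation level and costs about two further steps. A9 is an electron-rich, labile benzylic bromide that needs about three steps, and A8 needs a homologation sequence.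
- **Comparison:** on structure the two plans share the ring B pattern and the deprotection/oxidation endgame and are equal there. On mechanism the alternative has the better-documented key step but the more fragile stereocentre, whereas the chosen plan keeps C3 as a non-acidic CH until the last step. On step economy the alternative is longer by three to four steps.

Key step: step 6

Remark on the chemistry (assumption): the bromide-bearing carbon of 10 becomes C4 and the carbinol carbon becomes C2. With this mapping the S configuration of 13 requires (S)-10, and the enantiomer of the squaramide catalyst in step 5 is chosen accordingly.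

## Route

Step 1
Reactants: 1 1,2,3-trimethoxybenzene
Product: 2 1-iodo-2,3,4-trimethoxybenzene
Conditions: N-iodosuccinimide, CF3CO2H (cat.), MeCN, rt
Reagents that add atoms: N-iodosuccinimide, O=C1CCC(=O)N1I
Why: Electrophilic aromatic iodination; the iodonium equivalent attacks C4 of 1 (ortho to one methoxy group, para to another; C4 and C6 are equivalent by symmetry), and the reaction stops at the mono-iodide because iodine deactivates the ring.

Step 2
Reactants: 3 2,3-dimethoxyphenol
Product: 4 (2,3-dimethoxyphenoxy)triisopropylsilane
Conditions: i-Pr3SiCl, imidazole, DMF, rt
Reagents that add atoms: chlorotriisopropylsilane, CC(C)[Si](Cl)(C(C)C)C(C)C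
Why: Silylation of a phenol with a silyl chloride and imidazole; the triisopropylsilyl group has no aromatic C–H bonds to compete in step 3, is inert to Me3SiBr in step 5, and is the silyl ether most resistant to the bases of steps 4 and 6.

Step 3
Reactants: 4 (2,3-dimethoxyphenoxy)triisopropylsilane
Product: 6 [3,4-dimethoxy-5-(triisopropylsilyloxy)phenyl]boronic acid, via pinacol boronate 5 (not isolated)
Conditions: [Ir(OMe)(cod)]2 (cat.), 4,4'-di-tert-butyl-2,2'-bipyridine (cat.), B2pin2 (0.55 equiv), THF, 80 °C; then NaIO4, THF/H2O, then 1 M HCl, rt
Reagents that add atoms: bis(pinacolato)diboron, CC1(C)OB(OC1(C)C)B1OC(C)(C)C(C)(C)O1; water, O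
Why: Iridium-catalysed aromatic C–H borylation is governed by sterics and takes the only ring hydrogen of 4 without an ortho neighbour (the future C1'); oxidative cleavage of the pinacol by NaIO4 in the same flask then gives the free boronic acid that the nickel coupling of step 4 uses.

Step 4
Reactants: 6 [3,4-dimethoxy-5-(triisopropylsilyloxy)phenyl]boronic acid; 7 3-iodooxetane
Product: 8 3-[3,4-dimethoxy-5-(triisopropylsilyloxy)phenyl]oxetane
Conditions: NiI2 (cat.), trans-2-aminocyclohexanol·HCl (cat.), NaN(SiMe3)2, i-PrOH, 80 °C
Reagents that add atoms: none
Why: Nickel-catalysed Suzuki coupling of an arylboronic acid with a secondary alkyl iodide (amino alcohol ligand, alkoxide base), a reaction type established for 3-iodooxetane; the alkyl-radical/nickel pathway tolerates the β-oxygens and leaves the four-membered ring intact.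

Step 5
Reactants: 8 3-[3,4-dimethoxy-5-(triisopropylsilyloxy)phenyl]oxetane
Product: 10 (2S)-3-bromo-2-[3,4-dimethoxy-5-(triisopropylsilyloxy)phenyl]propan-1-ol, via trimethylsilyl ether 9 (not isolated)
Conditions: Me3SiBr, chiral arylpyrrolidine squaramide (cat.), t-BuOMe, –78 °C; then citric acid, MeOH, 0 °C
Reagents that add atoms: bromotrimethylsilane, C[Si](C)(C)Br
Why: Enantioselective desymmetrisation of a 3-substituted oxetane by squaramide anion-binding catalysis: the catalyst holds bromide and delivers it to one of the two enantiotopic CH2–O carbons of the silyl-activated ring, so the aryl-bearing carbon becomes a stereocentre without any bond to it being made, and the catalyst enantiomer is chosen to give S; mild acidic methanolysis frees the alcohol without base, so the ring cannot re-close.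

Step 6
Reactants: 2 1-iodo-2,3,4-trimethoxybenzene; 10 (2S)-3-bromo-2-[3,4-dimethoxy-5-(triisopropylsilyloxy)phenyl]propan-1-ol
Product: 11 (3S)-3-[3,4-dimethoxy-5-(triisopropylsilyloxy)phenyl]-6,7,8-trimethoxychroman
Conditions: 2 (1.5 equiv), Pd(OAc)2 (10 mol%), RuPhos (20 mol%), norbornene (1 equiv), Cs2CO3 (3 equiv), toluene, 100 °C
Reagents that add atoms: none
Why: Proposed new method: zerovalent palladium inserts into the C–I bond of 2, norbornene inserts, and the free ortho C–H bond (future C4a) is palladated to a five-membered aryl-norbornyl palladacycle; this takes up the primary C–Br bond of 10 to reach tetravalent palladium, reductive elimination forms C4–C4a, and with both ortho positions filled norbornene is expelled by β-carbon elimination. The resulting divalent arylpalladium at C8a binds the tethered alkoxide as a seven-membered chelate, and C–O reductive elimination forms O1–C8a, so ring C is closed as a six-membered ether in the second, intramolecular event of a formal [3+3] annulation. The closest known reaction type is the palladium–norbornene (Catellani) annulation of aryl iodides with epoxides to 2,3-dihydrobenzofurans, and the terminating event alone corresponds to the known palladium-catalysed intramolecular etherification of aryl halides with primary alcohols under bulky biaryl phosphines and Cs2CO3. No stereocentre is formed: C3 is β to both reacting carbons, no bond to it is made or broken, and the configuration of 10 passes into 11 provided 10 does not revert to the achiral 8, which the weak, sparingly soluble base in a non-polar solvent is chosen to suppress. Mono-alkylation and clean norbornene extrusion are secured by the C8 methoxy group, the single ortho substituent of 2. The selectivity that must be won is C–O reductive elimination over β-hydride loss from the primary alkoxide; the di-ortho-substituted aryl group and the bulky, electron-rich phosphine both favour reductive elimination.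

Step 7
Reactants: 11 (3S)-3-[3,4-dimethoxy-5-(triisopropylsilyloxy)phenyl]-6,7,8-trimethoxychroman
Product: 12 2,3-dimethoxy-5-[(3S)-6,7,8-trimethoxychroman-3-yl]phenol
Conditions: Bu4NF, AcOH, THF, 0 °C
Reagents that add atoms: none
Why: Fluoride cleaves the aryl O–Si bond (formation of the strong Si–F bond); acetic acid buffers the phenoxide so that the electron-rich phenol is not exposed to base and air, and nothing else in 11 reacts with fluoride.

Step 8
Reactants: 12 2,3-dimethoxy-5-[(3S)-6,7,8-trimethoxychroman-3-yl]phenol
Product: 13 abruquinone B (2,3-dimethoxy-5-[(3S)-6,7,8-trimethoxychroman-3-yl]-1,4-benzoquinone)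
Conditions: (KSO3)2NO, KH2PO4, H2O/acetone, 0 °C to rt
Reagents that add atoms: potassium nitrosodisulfonate, [K+].[K+].[O-]S(=O)(=O)N([O])S(=O)(=O)[O-]
Why: Teuber oxidation: one nitroxyl radical abstracts the phenolic hydrogen, a second adds at the free para carbon C2', and loss of imidodisulfonate gives the para-quinone; ring A has no free phenol and is not attacked, the pattern is that of a 2,3-dimethoxy-5-alkylphenol, and the buffered near-neutral medium protects the vinylogously acidic C3–H of the product.

## Compound list

1 | 1,2,3-trimethoxybenzene | COc1cccc(OC)c1OC | starting material
2 | 1-iodo-2,3,4-trimethoxybenzene | COc1ccc(I)c(OC)c1OC | intermediate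
3 | 2,3-dimethoxyphenol | COc1cccc(O)c1OC | starting material
4 | (2,3-dimethoxyphenoxy)triisopropylsilane | COc1cccc(O[Si](C(C)C)(C(C)C)C(C)C)c1OC | intermediate
5 | 2-[3,4-dimethoxy-5-(triisopropylsilyloxy)phenyl]-4,4,5,5-tetramethyl-1,3,2-dioxaborolane | COc1cc(B2OC(C)(C)C(C)(C)O2)cc(O[Si](C(C)C)(C(C)C)C(C)C)c1OC | intermediate
6 | [3,4-dimethoxy-5-(triisopropylsilyloxy)phenyl]boronic acid | COc1cc(B(O)O)cc(O[Si](C(C)C)(C(C)C)C(C)C)c1OC | intermediate
7 | 3-iodooxetane | IC1COC1 | starting material
8 | 3-[3,4-dimethoxy-5-(triisopropylsilyloxy)phenyl]oxetane | COc1cc(C2COC2)cc(O[Si](C(C)C)(C(C)C)C(C)C)c1OC | intermediate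
9 | {(2S)-3-bromo-2-[3,4-dimethoxy-5-(triisopropylsilyloxy)phenyl]propoxy}trimethylsilane | COc1cc([C@H](CBr)CO[Si](C)(C)C)cc(O[Si](C(C)C)(C(C)C)C(C)C)c1OC | intermediate
10 | (2S)-3-bromo-2-[3,4-dimethoxy-5-(triisopropylsilyloxy)phenyl]propan-1-ol | COc1cc([C@H](CBr)CO)cc(O[Si](C(C)C)(C(C)C)C(C)C)c1OC | intermediate
11 | (3S)-3-[3,4-dimethoxy-5-(triisopropylsilyloxy)phenyl]-6,7,8-trimethoxychroman | COc1cc([C@H]2COc3c(cc(OC)c(OC)c3OC)C2)cc(O[Si](C(C)C)(C(C)C)C(C)C)c1OC | intermediate
12 | 2,3-dimethoxy-5-[(3S)-6,7,8-trimethoxychroman-3-yl]phenol | COc1cc([C@H]2COc3c(cc(OC)c(OC)c3OC)C2)cc(O)c1OC | intermediate
13 | abruquinone B, 2,3-dimethoxy-5-[(3S)-6,7,8-trimethoxychroman-3-yl]cyclohexa-2,5-diene-1,4-dione | COC1=C(OC)C(=O)C([C@H]2COc3c(cc(OC)c(OC)c3OC)C2)=CC1=O | target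

## Step count and risks

Total: 8 steps. Longest linear sequence: 7 steps (from 3 through steps 2 to 8). Step 1 is a one-step branch that joins at step 6.

**Step 6 (key step, proposed new method).**
- What may go wrong: β-hydride elimination from the arylpalladium alkoxide may overtake C–O reductive elimination, because the primary alkoxide sits in a flexible seven-membered chelate. This would lead to ipso reduction of ring A and oxidation of the carbinol. Base-induced loss of HBr from 10, or closure back to the achiral four-membered ether, may consume the chiral partner and, if that ether then alkylated, erode the enantiomeric purity. The β-branched bromide may also be taken up slowly by the palladacycle, allowing aryl–aryl coupling of 2.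
- Fallback by known chemistry, from 10 back to 11: commercial 2,3,4-trimethoxyphenol is brominated ortho to the hydroxyl (N-bromosuccinimide, i-Pr2NH cat., CH2Cl2, 0 °C) to 6-bromo-2,3,4-trimethoxyphenol F1. A Mitsunobu etherification of 10 with F1 (PPh3, diisopropyl azodicarboxylate, THF, 0 °C to rt) forms O1–C2 and gives the bromoaryl ether {5-[(2S)-1-bromo-3-(2-bromo-4,5,6-trimethoxyphenoxy)propan-2-yl]-2,3-dimethoxyphenoxy}triisopropylsilane F2. Halogen–lithium exchange at the aryl bromide (t-BuLi, 2 equiv, THF, –78 °C to rt) followed by intramolecular displacement of the primary bromide (Parham cyclisation) forms C4–C4a and gives 11. The same carbons become C2 and C4 as in the key step, so the configuration is the same.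

**Step 4.**
- What may go wrong: loss of the silyl ether through attack of isopropoxide at 80 °C, and protodeboronation of the electron-rich boronic acid before transmetalation.
- Fallback, from 6 back to 8: oxetan-3-one is condensed with p-toluenesulfonyl hydrazide (MeOH, rt) to 4-methyl-N'-(oxetan-3-ylidene)benzenesulfonohydrazide F3. Heating F3 with 6 and Cs2CO3 in 1,4-dioxane at 110 °C effects the metal-free reductive coupling of a sulfonylhydrazone with a boronic acid (thermal loss of sulfinate and nitrogen, carbon–boron bond formation with 1,2-aryl shift, protodeboronation) and gives 8 without nickel or alkoxide.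

**Step 5.**
- What may go wrong: insufficient discrimination between the two enantiotopic C–O bonds, because uncatalysed ring opening by Me3SiBr or adventitious HBr competes with the catalyst-bound pathway.
- Fallback, from 8 back to 10: aqueous HBr (CH2Cl2, 0 °C) opens the ring without stereocontrol to racemic 3-bromo-2-[3,4-dimethoxy-5-(triisopropylsilyloxy)phenyl]propan-1-ol F4. This is resolved by lipase-catalysed acylation (Burkholderia cepacia lipase, vinyl acetate, t-BuOMe, rt). By the empirical size rule for primary alcohols the (S)-alcohol should be acylated faster, giving (2S)-3-bromo-2-[3,4-dimethoxy-5-(triisopropylsilyloxy)phenyl]propyl acetate F5. F5 is separated from the unreacted (R)-alcohol and cleaved with HCl in MeOH (acid, so the ring cannot re-form) to return to 10. If the enzyme shows the opposite preference, 10 is collected directly as the unreacted alcohol beside (2R)-3-bromo-2-[3,4-dimethoxy-5-(triisopropylsilyloxy)phenyl]propyl acetate F6.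

**Step 8.**
- What may go wrong: attack of the second nitroxyl radical at the less hindered ortho carbon C6' instead of the para carbon C2', which is flanked by two substituents; coupling of the phenoxyl radical; and base-induced tautomerisation of the quinone at C3 if the buffer fails.
- Fallback, from 12 back to 13: a two-electron oxidation with PhI(OCOCF3)2 (2.2 equiv, MeCN/H2O, 0 °C). Water adds para to the activated phenol to give, after tautomerisation, 2,3-dimethoxy-5-[(3S)-6,7,8-trimethoxychroman-3-yl]benzene-1,4-diol F7. F7 is oxidised in the same flask by the second equivalent to 13 under acidic, non-radical conditions.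

## Further compounds

F1 | step 6 | 6-bromo-2,3,4-trimethoxyphenol | COc1cc(Br)c(O)c(OC)c1OC
F2 | step 6 | {5-[(2S)-1-bromo-3-(2-bromo-4,5,6-trimethoxyphenoxy)propan-2-yl]-2,3-dimethoxyphenoxy}triisopropylsilane | COc1cc([C@H](CBr)COc2c(Br)cc(OC)c(OC)c2OC)cc(O[Si](C(C)C)(C(C)C)C(C)C)c1OC
F3 | step 4 | 4-methyl-N'-(oxetan-3-ylidene)benzenesulfonohydrazide | Cc1ccc(cc1)S(=O)(=O)NN=C1COC1
F4 | step 5 | racemic 3-bromo-2-[3,4-dimethoxy-5-(triisopropylsilyloxy)phenyl]propan-1-ol | COc1cc(C(CBr)CO)cc(O[Si](C(C)C)(C(C)C)C(C)C)c1OC
F5 | step 5 | (2S)-3-bromo-2-[3,4-dimethoxy-5-(triisopropylsilyloxy)phenyl]propyl acetate | COc1cc([C@H](CBr)COC(C)=O)cc(O[Si](C(C)C)(C(C)C)C(C)C)c1OC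
F6 | step 5 | (2R)-3-bromo-2-[3,4-dimethoxy-5-(triisopropylsilyloxy)phenyl]propyl acetate | COc1cc([C@@H](CBr)COC(C)=O)cc(O[Si](C(C)C)(C(C)C)C(C)C)c1OC
F7 | step 8 | 2,3-dimethoxy-5-[(3S)-6,7,8-trimethoxychroman-3-yl]benzene-1,4-diol | COc1c(O)cc([C@H]2COc3c(cc(OC)c(OC)c3OC)C2)c(O)c1OC
A1 | alternative 1 | 2-[(E)-2-{2-[(tert-butyldimethylsilyl)oxy]-3,4-dimethoxyphenyl}ethenyl]-4,5,6-trimethoxyphenol | COc1cc(/C=C/c2ccc(OC)c(OC)c2O[Si](C)(C)C(C)(C)C)c(O)c(OC)c1OC
A2 | alternative 1 | formaldehyde | C=O
A3 | alternative 1 | cis-fused 2,3,4,9,10-pentamethoxypterocarpan, C6a configured as C3 of 13 | COc1ccc2c(c1OC)O[C@H]3[C@@H]2COc4c3cc(OC)c(OC)c4OC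
A4 | alternative 1 | 2,3-dimethoxy-6-[(3S)-6,7,8-trimethoxychroman-3-yl]phenol | COc1ccc([C@H]2COc3c(cc(OC)c(OC)c3OC)C2)c(O)c1OC
A5 | alternative 2 | pentacarbonyl[(1,2-dimethoxyethenyl)(methoxy)carbene]chromium | COC=C(OC)C(OC)=[Cr](=C=O)(=C=O)(=C=O)(=C=O)=C=O
A6 | alternative 2 | tert-butyl({(2S)-2-[3,4-dimethoxy-2-(methoxymethoxy)phenyl]pent-4-yn-1-yl}oxy)dimethylsilane | COCOc1c([C@H](CC#C)CO[Si](C)(C)C(C)(C)C)ccc(OC)c1OC
A7 | alternative 2 | 2-{(2S)-3-[(tert-butyldimethylsilyl)oxy]-2-[3,4-dimethoxy-2-(methoxymethoxy)phenyl]propyl}-4,5,6-trimethoxyphenol | COCOc1c([C@H](Cc2cc(OC)c(OC)c(OC)c2O)CO[Si](C)(C)C(C)(C)C)ccc(OC)c1OC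
A8 | alternative 3 | 2-[3-(benzyloxy)-4,5-dimethoxyphenyl]acetic acid | COc1cc(CC(=O)O)cc(OCc2ccccc2)c1OC
A9 | alternative 3 | [2-(bromomethyl)-4,5,6-trimethoxyphenoxy](tert-butyl)dimethylsilane | COc1cc(CBr)c(O[Si](C)(C)C(C)(C)C)c(OC)c1OC
A10 | alternative 3 | 2,3,4-trimethoxy-6-methylidenecyclohexa-2,4-dien-1-one | C=C1C=C(OC)C(OC)=C(OC)C1=O
A11 | alternative 3 | (3S)-3-[3-(benzyloxy)-4,5-dimethoxyphenyl]-6,7,8-trimethoxychroman-2-one | COc1cc([C@H]2C(=O)Oc3c(cc(OC)c(OC)c3OC)C2)cc(OCc4ccccc4)c1OC
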